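**Retrosynthetic overview**
1. The rings are lettered along the chain A–O–B–O–C–O–D–O–E–O–F–O–G, from the terminal 2,4,6-trihydroxyphenyl ring A to the terminal 3,4,5-trihydroxyphenyl ring G. The target has no stereocentre.
2. Feature used: ring G is symmetric about the axis through G C1 and G C4, with oxygens on C3, C4 and C5 and the ring F oxygen on C1. C3–C4–C5 is therefore a 1,3-bis(benzyloxy)acetone, and C2–C1–C6 is a malonaldehyde unit already attached to the F C4 oxygen. A [3+3] condensation forms G C2–C3 and G C5–C6; ring G is the only ring built, and the other six are bought as arenes.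
3. The crowded F C4–O bond is made by O-alkylation of a 2,6-dimethoxyphenol. F C1 carries bromine through the ring synthesis, so block FG ends as an aryl bromide with free ortho positions.
4. The other five ether bonds are copper-catalysed couplings in which the oxygen always comes from the di-ortho-substituted phenol. Rings B and D enter as O-benzyl-4-bromo-2,6-dimethoxyphenol (hydrogenolysis frees the next phenol). Rings C and E enter as ortho-bromobenzaldehydes (CHO activates C–Br, then becomes the next phenol by Baeyer–Villiger oxidation).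
5. Order: G on F (steps 1–5); A+B, +C, +D, +E (steps 6–15); A–E phenol + FG bromide (step 16); hydrogenolysis and BBr3 (steps 17–18).

Key step: step 4

Remark: free rotation about all diaryl ether bonds is assumed, so the only stereodescriptor in the route is the C=C geometry of 6. Compounds 1, 2, 5, 7, 12, 15 and 23 are taken as purchasable.

**Step 1**
Reactants: 1 4-bromo-2,6-dimethoxyphenol; 2 bromoacetaldehyde diethyl acetal
Product: 3 5-bromo-2-(2,2-diethoxyethoxy)-1,3-dimethoxybenzene
Conditions: K2CO3, KI (cat.), DMF, 110 °C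
Reagents that add atoms: none
Why: Williamson ether synthesis, in which the phenoxide of 1, although flanked by two methoxy groups, displaces the primary bromide on heating, so the crowded F C4–O bond arises by alkylation and the aryl bromide is untouched.

**Step 2**
Reactants: 3 5-bromo-2-(2,2-diethoxyethoxy)-1,3-dimethoxybenzene
Product: 4 2-(4-bromo-2,6-dimethoxyphenoxy)acetaldehyde
Conditions: 2 M aq. HCl, THF, 60 °C; used crude
Reagents that add atoms: water, O
Why: Acid-catalysed acetal hydrolysis, to which aryl ethers and the aryl bromide are inert.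

**Step 3**
Reactants: 4 2-(4-bromo-2,6-dimethoxyphenoxy)acetaldehyde; 5 N,N-dimethylformamide dimethyl acetal
Product: 6 (Z)-2-(4-bromo-2,6-dimethoxyphenoxy)-3-(dimethylamino)prop-2-enal
Conditions: 5 (2 equiv), toluene, 85 °C, slow addition of 4
Reagents that add atoms: none
Why: Aminomethylenation of an activated methylene with a formamide acetal, in which the CH2 between CHO and the aryloxy oxygen condenses with loss of two methanol and the push–pull product settles with NMe2 trans to CHO.

**Step 4**
Reactants: 6 (Z)-2-(4-bromo-2,6-dimethoxyphenoxy)-3-(dimethylamino)prop-2-enal; 7 1,3-bis(benzyloxy)propan-2-one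
Product: 9 2,6-bis(benzyloxy)-4-(4-bromo-2,6-dimethoxyphenoxy)phenol, via dienaminone 8 (not isolated)
Conditions: KOtBu (2.5 equiv), THF/t-BuOH, 0 °C, slow addition of 7, then 65 °C, Ar; AcOH quench
Reagents that add atoms: none
Why: Proposed new method: the potassium enolate of 7 should add to the formyl carbon of 6, and E1cB loss of water should give the push–pull dienaminone 8, which sets the bond G C5–C6. Deprotonation of the remaining CH2OBn group lets that carbon attack the NMe2-bearing terminus, forming G C2–C3 and closing ring G by a 6-endo-trig addition–elimination (formally a 6π closure of the trienolate); loss of HNMe2 and enolisation then give the phenoxide irreversibly. The closest known reaction type is the [3+3] phenol synthesis from 1,3-disubstituted acetones with nitromalonaldehyde salts, vinamidinium salts or 3-aminoacroleins, but the pairing of a 2-aryloxy three-carbon unit with a 1,3-dialkoxyacetone has not been shown. No stereocentre is created, and because both partners are symmetric about the future G C1–C4 axis, either order of bond formation leads to the same phenol. The step needs cross-condensation over self-aldol of 7; this is secured because the self-aldol is reversible while the cross-product is removed by aromatisation, and because 7 is kept dilute by slow addition. The aryl bromide, methyl ethers and benzyl ethers should tolerate KOtBu at this temperature.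

**Step 5**
Reactants: 9 2,6-bis(benzyloxy)-4-(4-bromo-2,6-dimethoxyphenoxy)phenol
Product: 10 1,2,3-tris(benzyloxy)-5-(4-bromo-2,6-dimethoxyphenoxy)benzene (block FG bromide)
Conditions: BnBr, K2CO3, DMF, 50 °C
Reagents that add atoms: benzyl bromide, BrCc1ccccc1
Why: Williamson benzylation of the G C4 phenol, which masks the only acidic site before the copper coupling.

**Step 6**
Reactants: 1 4-bromo-2,6-dimethoxyphenol
Product: 11 2-(benzyloxy)-5-bromo-1,3-dimethoxybenzene
Conditions: BnBr, K2CO3, DMF, 50 °C
Reagents that add atoms: benzyl bromide, BrCc1ccccc1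
Why: Williamson benzylation gives one building block that serves for both ring B and ring D.

**Step 7**
Reactants: 12 2,4,6-trimethoxyphenol; 11 2-(benzyloxy)-5-bromo-1,3-dimethoxybenzene
Product: 13 2-[4-(benzyloxy)-3,5-dimethoxyphenoxy]-1,3,5-trimethoxybenzene (dimer AB benzyl ether)
Conditions: CuI (10 mol%), picolinic acid (20 mol%), K3PO4, DMSO, 90 °C, Ar
Reagents that add atoms: none
Why: Ligand-accelerated Ullmann diaryl ether synthesis, a catalyst system suited to di-ortho-substituted phenols, applied here to a bromide whose two ortho positions are free.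

**Step 8**
Reactants: 13 2-[4-(benzyloxy)-3,5-dimethoxyphenoxy]-1,3,5-trimethoxybenzene
Product: 14 2,6-dimethoxy-4-(2,4,6-trimethoxyphenoxy)phenol (dimer AB phenol)
Conditions: H2 (1 atm), 10% Pd/C, EtOAc/MeOH, rt
Reagents that add atoms: none
Why: Catalytic hydrogenolysis of a benzyl aryl ether, which leaves methyl ethers and the diaryl ether intact.

**Step 9**
Reactants: 15 5-bromo-1,2,3-trimethoxybenzene
Product: 17 6-bromo-2,3,4-trimethoxybenzaldehyde, via chloro(methoxy)methyl arene 16 (not isolated)
Conditions: Cl2CHOMe, TiCl4, CH2Cl2, 0 °C; then ice-water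
Reagents that add atoms: dichloromethyl methyl ether, COC(Cl)Cl; water, O
Why: Rieche formylation, in which the two free ring positions of 15 are equivalent (ortho to Br and OMe, para to OMe), so only one aldehyde can form.

**Step 10**
Reactants: 14 2,6-dimethoxy-4-(2,4,6-trimethoxyphenoxy)phenol; 17 6-bromo-2,3,4-trimethoxybenzaldehyde
Product: 18 2,3,4-trimethoxy-6-[2,6-dimethoxy-4-(2,4,6-trimethoxyphenoxy)phenoxy]benzaldehyde (trimer ABC aldehyde)
Conditions: CuI (20 mol%), picolinic acid (40 mol%), K3PO4, DMSO, 100 °C, Ar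
Reagents that add atoms: none
Why: Ullmann condensation of a phenol with an ortho-bromobenzaldehyde, in which the ortho formyl group activates the C–Br bond enough to offset the crowding of the ring B phenoxide and cannot enolise under the base.

**Step 11**
Reactants: 18 trimer ABC aldehyde
Product: 20 2,3,4-trimethoxy-6-[2,6-dimethoxy-4-(2,4,6-trimethoxyphenoxy)phenoxy]phenol (trimer ABC phenol), via trimer formate 19 (not isolated)
Conditions: mCPBA, CH2Cl2, 0 °C to rt; then K2CO3 (cat.), MeOH, rt, Ar
Reagents that add atoms: mCPBA (3-chloroperbenzoic acid), O=C(OO)c1cccc(Cl)c1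
Why: Baeyer–Villiger oxidation with aryl migration, favoured by the ortho and para oxygen donors of ring C, followed by methanolysis of the formate to free C C2–OH.

**Step 12**
Reactants: 20 trimer ABC phenol; 11 2-(benzyloxy)-5-bromo-1,3-dimethoxybenzene
Product: 21 1-[4-(benzyloxy)-3,5-dimethoxyphenoxy]-2,3,4-trimethoxy-6-[2,6-dimethoxy-4-(2,4,6-trimethoxyphenoxy)phenoxy]benzene (tetramer ABCD benzyl ether)
Conditions: 11 (1.5 equiv), CuI (20 mol%), picolinic acid (40 mol%), K3PO4, DMSO, 100 °C, Ar
Reagents that add atoms: none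
Why: Ullmann diaryl ether synthesis in the favourable steric sense, with the oxygen from the crowded C C2 phenol and the carbon from the unhindered bromide 11, which can be used in excess.

**Step 13**
Reactants: 21 tetramer ABCD benzyl ether
Product: 22 4-{2,3,4-trimethoxy-6-[2,6-dimethoxy-4-(2,4,6-trimethoxyphenoxy)phenoxy]phenoxy}-2,6-dimethoxyphenol (tetramer ABCD phenol)
Conditions: H2 (1 atm), 10% Pd/C, EtOAc/MeOH, rt
Reagents that add atoms: none
Why: Catalytic hydrogenolysis removes the only benzyl group and frees D C4–OH.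

**Step 14**
Reactants: 22 tetramer ABCD phenol; 23 2-bromo-4,6-dimethoxybenzaldehyde
Product: 24 pentamer A–E aldehyde (D C4–O bonded to C2 of a 4,6-dimethoxybenzaldehyde; the CHO sits on E C2)
Conditions: 23 (1.5 equiv), CuI (20 mol%), picolinic acid (40 mol%), K3PO4, DMSO, 100 °C, Ar
Reagents that add atoms: none
Why: Ullmann condensation with an ortho-bromobenzaldehyde as in step 10, here with both methoxy groups meta to the C–Br carbon, so they do not deactivate it.

**Step 15**
Reactants: 24 pentamer A–E aldehyde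
Product: 26 pentamer A–E phenol (free OH on E C2), via pentamer formate 25 (not isolated)
Conditions: mCPBA, CH2Cl2, 0 °C to rt; then K2CO3 (cat.), MeOH, rt, Ar
Reagents that add atoms: mCPBA (3-chloroperbenzoic acid), O=C(OO)c1cccc(Cl)c1
Why: Baeyer–Villiger oxidation of a 2,4,6-trioxygenated benzaldehyde, whose aryl group migrates readily, followed by formate methanolysis; the other rings carry only ethers and should react much more slowly with the peracid.

**Step 16**
Reactants: 26 pentamer A–E phenol; 10 block FG bromide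
Product: 27 protected heptamer A–G (fourteen methyl ethers on rings A–F; three benzyl ethers on ring G)
Conditions: CuI (30 mol%), picolinic acid (60 mol%), K3PO4, DMSO, 100 °C, Ar
Reagents that add atoms: none
Why: Ullmann diaryl ether synthesis forms E C2–O–F C1 from the crowded phenol and an aryl bromide with free ortho positions, and methyl and benzyl ethers are inert to the conditions.

**Step 17**
Reactants: 27 protected heptamer A–G
Product: 28 heptamer tetradecamethyl ether with free 3,4,5-trihydroxyphenyl ring G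
Conditions: H2 (1 atm), 10% Pd/C, THF/MeOH, rt; kept under Ar
Reagents that add atoms: none
Why: Catalytic hydrogenolysis of the three benzyl ethers before the Lewis acid step avoids benzyl cations that would C-alkylate the electron-rich rings.

**Step 18**
Reactants: 28 heptamer tetradecamethyl ether
Product: 29 CNP0351377.0 (target)
Conditions: BBr3 (30 equiv), CH2Cl2, −78 °C to rt, Ar; then ice-water, EtOAc; Sephadex LH-20, degassed MeOH
Reagents that add atoms: none
Why: Lewis acid cleavage of aryl methyl ethers with BBr3 breaks only the O–CH3 bonds, because diaryl ether C–O bonds offer no carbon open to bromide attack.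

**Compound list**
1 | 4-bromo-2,6-dimethoxyphenol | COc1cc(Br)cc(OC)c1O | starting material
2 | bromoacetaldehyde diethyl acetal | CCOC(CBr)OCC | starting material
3 | 5-bromo-2-(2,2-diethoxyethoxy)-1,3-dimethoxybenzene | CCOC(COc1c(OC)cc(Br)cc1OC)OCC | intermediate
4 | 2-(4-bromo-2,6-dimethoxyphenoxy)acetaldehyde | O=CCOc1c(OC)cc(Br)cc1OC | intermediate
5 | N,N-dimethylformamide dimethyl acetal | COC(OC)N(C)C | starting material
6 | (Z)-2-(4-bromo-2,6-dimethoxyphenoxy)-3-(dimethylamino)prop-2-enal | CN(C)/C=C(/C=O)Oc1c(OC)cc(Br)cc1OC | intermediate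
7 | 1,3-bis(benzyloxy)propan-2-one | O=C(COCc1ccccc1)COCc1ccccc1 | starting material
8 | 1,3-bis(benzyloxy)-5-(4-bromo-2,6-dimethoxyphenoxy)-6-(dimethylamino)hexa-3,5-dien-2-one (C=C geometry labile; not isolated) | CN(C)C=C(Oc1c(OC)cc(Br)cc1OC)C=C(OCc1ccccc1)C(=O)COCc1ccccc1 | intermediate
9 | 2,6-bis(benzyloxy)-4-(4-bromo-2,6-dimethoxyphenoxy)phenol | Oc1c(OCc2ccccc2)cc(Oc2c(OC)cc(Br)cc2OC)cc1OCc1ccccc1 | intermediate
10 | 1,2,3-tris(benzyloxy)-5-(4-bromo-2,6-dimethoxyphenoxy)benzene | COc1cc(Br)cc(OC)c1Oc1cc(OCc2ccccc2)c(OCc2ccccc2)c(OCc2ccccc2)c1 | intermediate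
11 | 2-(benzyloxy)-5-bromo-1,3-dimethoxybenzene | COc1cc(Br)cc(OC)c1OCc1ccccc1 | intermediate
12 | 2,4,6-trimethoxyphenol | COc1cc(OC)c(O)c(OC)c1 | starting material
13 | 2-[4-(benzyloxy)-3,5-dimethoxyphenoxy]-1,3,5-trimethoxybenzene | COc1cc(OC)c(Oc2cc(OC)c(OCc3ccccc3)c(OC)c2)c(OC)c1 | intermediate
14 | 2,6-dimethoxy-4-(2,4,6-trimethoxyphenoxy)phenol | COc1cc(OC)c(Oc2cc(OC)c(O)c(OC)c2)c(OC)c1 | intermediate
15 | 5-bromo-1,2,3-trimethoxybenzene | COc1cc(Br)cc(OC)c1OC | starting material
16 | 1-bromo-2-[chloro(methoxy)methyl]-3,4,5-trimethoxybenzene (racemic; not isolated) | COC(Cl)c1c(Br)cc(OC)c(OC)c1OC | intermediate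
17 | 6-bromo-2,3,4-trimethoxybenzaldehyde | COc1cc(Br)c(C=O)c(OC)c1OC | intermediate
18 | trimer ABC aldehyde | COc1cc(OC)c(Oc2cc(OC)c(Oc3cc(OC)c(OC)c(OC)c3C=O)c(OC)c2)c(OC)c1 | intermediate
19 | trimer ABC formate (not isolated) | COc1cc(OC)c(Oc2cc(OC)c(Oc3cc(OC)c(OC)c(OC)c3OC=O)c(OC)c2)c(OC)c1 | intermediate
20 | trimer ABC phenol | COc1cc(OC)c(Oc2cc(OC)c(Oc3cc(OC)c(OC)c(OC)c3O)c(OC)c2)c(OC)c1 | intermediate
21 | tetramer ABCD benzyl ether | COc1cc(OC)c(Oc2cc(OC)c(Oc3cc(OC)c(OC)c(OC)c3Oc3cc(OC)c(OCc4ccccc4)c(OC)c3)c(OC)c2)c(OC)c1 | intermediate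
22 | tetramer ABCD phenol | COc1cc(OC)c(Oc2cc(OC)c(Oc3cc(OC)c(OC)c(OC)c3Oc3cc(OC)c(O)c(OC)c3)c(OC)c2)c(OC)c1 | intermediate
23 | 2-bromo-4,6-dimethoxybenzaldehyde | COc1cc(Br)c(C=O)c(OC)c1 | starting material
24 | pentamer A–E aldehyde | COc1cc(OC)c(Oc2cc(OC)c(Oc3cc(OC)c(OC)c(OC)c3Oc3cc(OC)c(Oc4cc(OC)cc(OC)c4C=O)c(OC)c3)c(OC)c2)c(OC)c1 | intermediate
25 | pentamer A–E formate (not isolated) | COc1cc(OC)c(Oc2cc(OC)c(Oc3cc(OC)c(OC)c(OC)c3Oc3cc(OC)c(Oc4cc(OC)cc(OC)c4OC=O)c(OC)c3)c(OC)c2)c(OC)c1 | intermediate
26 | pentamer A–E phenol | COc1cc(OC)c(Oc2cc(OC)c(Oc3cc(OC)c(OC)c(OC)c3Oc3cc(OC)c(Oc4cc(OC)cc(OC)c4O)c(OC)c3)c(OC)c2)c(OC)c1 | intermediate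
27 | protected heptamer A–G | COc1cc(OC)c(Oc2cc(OC)c(Oc3cc(OC)c(OC)c(OC)c3Oc3cc(OC)c(Oc4cc(OC)cc(OC)c4Oc4cc(OC)c(Oc5cc(OCc6ccccc6)c(OCc6ccccc6)c(OCc6ccccc6)c5)c(OC)c4)c(OC)c3)c(OC)c2)c(OC)c1 | intermediate
28 | heptamer tetradecamethyl ether, ring G free | COc1cc(OC)c(Oc2cc(OC)c(Oc3cc(OC)c(OC)c(OC)c3Oc3cc(OC)c(Oc4cc(OC)cc(OC)c4Oc4cc(OC)c(Oc5cc(O)c(O)c(O)c5)c(OC)c4)c(OC)c3)c(OC)c2)c(OC)c1 | intermediate
29 | CNP0351377.0 | Oc1cc(O)c(Oc2cc(O)c(Oc3cc(O)c(O)c(O)c3Oc3cc(O)c(Oc4cc(O)cc(O)c4Oc4cc(O)c(Oc5cc(O)c(O)c(O)c5)c(O)c4)c(O)c3)c(O)c2)c(O)c1 | target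

**Step count**
- Total step count: 18.
- Longest linear sequence: 12 steps (6, 7, 8, 10, 11, 12, 13, 14, 15, 16, 17, 18).
- The branch that carries the key step (1–5) joins at step 16.

**Steps most likely to fail**

Risk 1, step 4 (labelled step).
- What may go wrong: ketone 7 may be consumed by self-aldol and base-induced decay. The water released may hydrolyse the enaminal to an unreactive malonaldehyde enolate. The sequence may also stall at the open-chain stage without ring closure.
- Fallback (known chemistry): it sets out from 15 and 1 and comes back at 10, taking ring G as a bought arene instead of building it. BBr3 demethylation of 15 gives 5-bromobenzene-1,2,3-triol F1. Perbenzylation (BnBr, K2CO3, DMF) gives 1,2,3-tris(benzyloxy)-5-bromobenzene F2. Bromine–lithium exchange with n-BuLi in THF at −78 °C gives 3,4,5-tris(benzyloxy)phenyllithium F3. Trapping with B(OiPr)3 and hydrolysis with dilute HCl give 3,4,5-tris(benzyloxy)phenylboronic acid F4. Chan–Evans–Lam coupling of F4 with phenol 1 (Cu(OAc)2, pyridine, 4 Å sieves, CH2Cl2, dry air, rt) tolerates the aryl bromide of 1 and gives 10.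

Risk 2, step 16.
- What may go wrong: activation of the electron-rich, unactivated C–Br bond of 10 may be slow. Reduction of the bromide and oxidation of the crowded phenoxide may compete, and neither precious partner can be used in excess.
- Fallback: it sets out from 10 and comes back at 27, inverting the role of block FG. Exchange of 10 with n-BuLi in THF at −78 °C gives 4-[3,4,5-tris(benzyloxy)phenoxy]-3,5-dimethoxyphenyllithium F5. B(OiPr)3 followed by dilute HCl gives 4-[3,4,5-tris(benzyloxy)phenoxy]-3,5-dimethoxyphenylboronic acid F6. This is joined to phenol 26 by an oxidative Chan–Evans–Lam coupling at room temperature (Cu(OAc)2, pyridine, 4 Å sieves, CH2Cl2, dry air) to give 27.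

Risk 3, step 18.
- What may go wrong: cleavage of the fourteen methyl ethers may be incomplete once partly cleaved borates precipitate. The free polyphenol may oxidise in air during aqueous isolation and chromatography.
- Fallback: it sets out from 28 and comes back at 29 by a derivatise–purify–release sequence. After BBr3 treatment and quench, the crude material is not purified but peracetylated (Ac2O, pyridine, rt) to the heptadecaacetate of the target F7. F7 is neutral and air-stable and can be separated on silica from under-cleaved congeners, which can be resubmitted. Acid-catalysed methanolysis (HCl from AcCl in degassed MeOH, 40 °C, Ar) then releases 29 without passing through oxidisable phenolates.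

**Further compounds**
F1 | step 4 | 5-bromobenzene-1,2,3-triol | Oc1cc(Br)cc(O)c1O
F2 | step 4 | 1,2,3-tris(benzyloxy)-5-bromobenzene | Brc1cc(OCc2ccccc2)c(OCc2ccccc2)c(OCc2ccccc2)c1
F3 | step 4 | 3,4,5-tris(benzyloxy)phenyllithium | [Li]c1cc(OCc2ccccc2)c(OCc2ccccc2)c(OCc2ccccc2)c1
F4 | step 4 | 3,4,5-tris(benzyloxy)phenylboronic acid | OB(O)c1cc(OCc2ccccc2)c(OCc2ccccc2)c(OCc2ccccc2)c1
F5 | step 16 | 4-[3,4,5-tris(benzyloxy)phenoxy]-3,5-dimethoxyphenyllithium | [Li]c1cc(OC)c(Oc2cc(OCc3ccccc3)c(OCc3ccccc3)c(OCc3ccccc3)c2)c(OC)c1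
F6 | step 16 | 4-[3,4,5-tris(benzyloxy)phenoxy]-3,5-dimethoxyphenylboronic acid | OB(O)c1cc(OC)c(Oc2cc(OCc3ccccc3)c(OCc3ccccc3)c(OCc3ccccc3)c2)c(OC)c1
F7 | step 18 | heptadecaacetate of the target | CC(=O)Oc1cc(OC(C)=O)c(Oc2cc(OC(C)=O)c(Oc3cc(OC(C)=O)c(OC(C)=O)c(OC(C)=O)c3Oc3cc(OC(C)=O)c(Oc4cc(OC(C)=O)cc(OC(C)=O)c4Oc4cc(OC(C)=O)c(Oc5cc(OC(C)=O)c(OC(C)=O)c(OC(C)=O)c5)c(OC(C)=O)c4)c(OC(C)=O)c3)c(OC(C)=O)c2)c(OC(C)=O)c1
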